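Readings and results are simulated from invented constants; noise was put on by code.

The vessel is closed and stirred and Q is held, so the charge of E and Z together is your limiting reagent, and its books can be kept in fractions of that charge.

all flasks: E 0.93 M; Z 0.93 M; Q 120 mM (held)

| flask | L | remark | time |
|---|---|---|---|
| amber | 8.3 mM | run made earlier |  |
| blue | 14 mM | run made earlier |  |
| alder | 25 mM |  | 8.0 min |
| elm | 8.0 mM |  | 15 min |

| run | time / min | X / % | D / % |
|---|---|---|---|
| amber | 1.33 | 6 | 1 |
| amber | 3.00 | 11 | 3 |
| amber | 4.00 | 12 | 2 |
| amber | 6.00 | 22 | 7 |
| blue | 1.33 | 6 | 1 |
| blue | 3.00 | 11 | 5 |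
| blue | 4.00 | 12 | 5 |
| blue | 6.00 | 22 | 7 |

(standard deviation of a reading: 1.5 percentage points)

- L is single-handed; E and Z are mirror images of each other, charged as a racemate, each of them at the stated concentration
- at the start none of Q is in solution
- an excess is the difference of the two amounts in percent of their sum
- an excess is below zero if the other one leads

1. which one finishes higher in excess of X over D ("neither" within 2 percentage points) (alder / elm / neither)
2. excess of X over D at the end, alder
3. excess of X over D at the end, elm

Open the ledger at amber, 6.00 min: X reads 22%, D reads 7%, and by subtraction the remaining 71.0% is still E and Z. Blue, with 14 mM of L against 8.3 mM, enters the same two figures at that time. Pooled over both runs, the readings give 0.767 as the split, the share of every turned mole that lands in X. It reads 0.773 over the earlier two readings of each run and 0.764 over the later two. A ledger with separate books for E and Z that never mix has X's entry thin as E thins, and these readings, each scattering by 1.5 percentage points, show no sag that I can tell from that scatter. My own reckoning therefore carries the split unchanged to alder and elm, which makes the excess 53.4% in both, and my answer is neither.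

The forecast says alder, with 47% (38% to 55%) for alder and 30% (21% to 39%) for elm, on the ground that “Alder finishes higher because it stops earlier”.

The flask gives neither: alder 47.3%, elm 47.2%. Elm stands 17 points above the forecast, and my 53.4%, from a split of 0.767, stands 6.1 points above alder.

    J + L + E → L + X (k = 14.0 M⁻² s⁻¹)
    J + L + Z → L + D (k = 4.80 M⁻² s⁻¹)
    E ⇌ Z (k = 0.0100 s⁻¹)
    Q ⇌ J, rate k4*(csat - [J]) (kL = 0.0140 s⁻¹)
    2 L → G (k = 0.150 M⁻¹ s⁻¹)

At 15.0 min in elm, the step to X uses E more slowly than the forward step from E to Z taken alone, at 0.18 of its rate. E stands there at 19.9% and Z at 21.1% of the two together charged, as in a dynamic kinetic resolution. Elm read at 25 min has E at 9.17% and Z at 9.80% of the two together charged, so the split puts 62.2% in X at an excess of 53.4%; computed, X stands at 59.6% and the excess at 47.0%.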